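**Retrosynthetic overview**

1. The target is a (2S,3S)-trans-2-aryl-3-methyl-2,3-dihydrobenzofuran (ring A = benzo ring, ring B = dihydrofuran ring, ring C = 3,4-dimethoxyphenyl; locants O1, C2, C3, C3a, C4–C7, C7a) carrying an erythro (1R,2S)-propane-1,2-diol on C5. The diol is cut back to an α-hydroxy ketone (chelation-controlled reduction), and the C5–C1' bond to a C5 aryllithium plus a Weinreb amide of L-lactic acid, which leaves a C5 bromide.
2. Ring B, the only ring to be made, is opened in one operation at O1–C7a and at C2–C3: C2 and O1 become the carbonyl group of 3,4-dimethoxybenzaldehyde, and C3–C3a–C7a becomes a 2-ethylaryl p-tolyl sulfoxide.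
3. Enabling feature: C7a (which carries O1) and the benzylic, methyl-bearing C3 both sit on C3a of ring A. One sulfinyl group on C7a can therefore direct lithiation of C3, relay its chirality to C3, and then leave when the O1 alkoxide born at C2 closes the five-membered ring; C2, an aryl carbinol carbon, maps onto a non-enolisable aromatic aldehyde.
4. The sulfoxide comes from a commercial aniline by Sandmeyer iodination, Andersen sulfinylation and benzylic methylation. Rings A and C are bought; ring B is formed in step 4.

Key step: step 4

Remark (assumption): the sense of 1,4-induction from sulfur to C3 in step 4 is taken from the lithium chelate model given there, (S) at sulfur giving (S) at C3. Should the opposite sense be found, the mirror-image sulfinate, (1S,2R,5S)-menthyl (R)-p-toluenesulfinate, would be used in step 2 with nothing else changed.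

**Route**

Step 1
Reactants: 1 4-bromo-2-methoxy-6-methylaniline
Product: 3 5-bromo-2-iodo-1-methoxy-3-methylbenzene, via diazonium chloride 2 (not isolated)
Conditions: NaNO2, aq. HCl, MeCN, 0 °C; then KI, 0 °C → rt
Reagents that add atoms: potassium iodide, [K+].[I-]
Why: Sandmeyer-type iododediazoniation, in which iodide reduces the arenediazonium ion and the aryl radical is captured as the aryl iodide without copper, while the bromide, methoxy and methyl groups are inert.

Step 2
Reactants: 3 5-bromo-2-iodo-1-methoxy-3-methylbenzene; 4 (1R,2S,5R)-(−)-menthyl (S)-p-toluenesulfinate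
Product: 6 (S)-5-bromo-1-methoxy-3-methyl-2-(p-tolylsulfinyl)benzene, via aryl Grignard reagent 5 (not isolated)
Conditions: i-PrMgCl·LiCl, THF, −20 °C; then 4, THF, −40 → 0 °C
Reagents that add atoms: none
Why: Andersen sulfoxide synthesis, in which iodine–magnesium exchange (far faster than exchange of the bromide) gives the aryl Grignard reagent, which displaces mentholate at sulfur with inversion, so that the (S) sulfinate should give the (S) sulfoxide (ring A outranks p-tolyl, hence the same descriptor).

Step 3
Reactants: 6 (S)-5-bromo-1-methoxy-3-methyl-2-(p-tolylsulfinyl)benzene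
Product: 8 (S)-5-bromo-1-ethyl-3-methoxy-2-(p-tolylsulfinyl)benzene, via benzylic lithium 7 (not isolated)
Conditions: LiN(i-Pr)2, THF, −78 °C; then MeI, −78 °C
Reagents that add atoms: iodomethane, CI
Why: Lateral lithiation followed by SN2 methylation, in which the sulfinyl oxygen guides the amide base to the neighbouring methyl group and stabilises the benzylic anion by chelation; no carbon stereocentre is formed and sulfur is untouched.

Step 4
Reactants: 8 (S)-5-bromo-1-ethyl-3-methoxy-2-(p-tolylsulfinyl)benzene; 9 3,4-dimethoxybenzaldehyde
Product: 12 (2S,3S)-5-bromo-2-(3,4-dimethoxyphenyl)-7-methoxy-3-methyl-2,3-dihydro-1-benzofuran, via benzylic lithium 10 (not isolated), via lithium alkoxide 11 (not isolated)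
Conditions: LiN(i-Pr)2, THF, −78 °C; then 9, −78 °C; then KOt-Bu, 18-crown-6, −78 → 40 °C
Reagents that add atoms: none
Why: Proposed new method: LiN(i-Pr)2 removes a benzylic proton of the ethyl group of 8 under direction of the ortho sulfinyl oxygen, the chelated benzylic lithium 10 adds to aldehyde 9 (C2–C3 bond), and alkoxide 11, after exchange of lithium for potassium, attacks the sulfinyl-bearing carbon C7a and expels p-toluenesulfenate (O1–C7a bond) in an addition–elimination SNAr at the ipso position. The closest known reaction type is the anionic tandem in which ortho-sulfinyl benzylic carbanions add to imines and the amide nitrogen then displaces the sulfinyl group to give indolines, and the addition of such carbanions to aldehydes is itself known; new is the closure by oxygen, reasoned to work because a crown-ether-separated potassium alkoxide is a nucleophile of comparable strength held in the same geometry, because attack at sulfur cannot expel a carbanion and is therefore unproductive, and because the para bromine helps to carry the negative charge of the addition step. Ring B closes in the 5-exo-trig mode. C3 is controlled by the sulfur stereocentre: in the six-membered chelate of 10 (C3, C3a, C7a, S, O, Li) the 7-methoxy group pushes the p-tolyl group out of the ring-A plane to the face opposite to O–Li, the C3 methyl group turns away from sulfur, and the aldehyde is delivered on the lithium-bearing face, which for (S) sulfur should give (S) at C3. C2 is set in the same addition, with the lithium-bound carbonyl oxygen on the sulfinyl side and ring C lying between H and CH3 of C3 and not next to ring A, which should give the (1S,2S) anti alkoxide and hence the trans ring, also the more stable arrangement. The step needs benzylic deprotonation in preference to ring metalation next to the bromide, secured by the proximity effect of the sulfinyl group with a lithium amide at −78 °C, and ipso attack in preference to any other pathway of the alkoxide, secured because the oxygen sits exactly five atoms from C7a.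

Step 5
Reactants: 13 ethyl (S)-lactate
Product: 14 (S)-2-hydroxy-N-methoxy-N-methylpropanamide
Conditions: MeNH(OMe)·HCl, i-PrMgCl, THF, −20 → 0 °C
Reagents that add atoms: N,O-dimethylhydroxylamine hydrochloride, CNOC.Cl
Why: Weinreb amide formation by aminolysis of the ester with the magnesium amide generated in the flask, the stereocentre being shielded from enolisation as the neighbouring magnesium alkoxide.

Step 6
Reactants: 14 (S)-2-hydroxy-N-methoxy-N-methylpropanamide
Product: 15 (S)-N-methoxy-N-methyl-2-(triethylsilyloxy)propanamide
Conditions: Et3SiCl, imidazole, CH2Cl2, 0 °C → rt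
Reagents that add atoms: chlorotriethylsilane, CC[Si](Cl)(CC)CC
Why: Standard silylation of a secondary alcohol, giving an ether that should survive the organolithium step and fall off under mild aqueous acid.

Step 7
Reactants: 12 (2S,3S)-5-bromo-2-(3,4-dimethoxyphenyl)-7-methoxy-3-methyl-2,3-dihydro-1-benzofuran; 15 (S)-N-methoxy-N-methyl-2-(triethylsilyloxy)propanamide
Product: 19 (2S)-1-[(2S,3S)-2-(3,4-dimethoxyphenyl)-7-methoxy-3-methyl-2,3-dihydro-1-benzofuran-5-yl]-2-hydroxypropan-1-one, via aryllithium 16 (not isolated), via tetrahedral lithium adduct 17 (not isolated), via silyl ketone 18 (not isolated)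
Conditions: n-BuLi, THF, −78 °C; then 15, −78 → −20 °C; then 1 M aq. HCl, THF, 0 °C → rt
Reagents that add atoms: none
Why: Bromine–lithium exchange followed by Weinreb ketone synthesis, in which the chelated tetrahedral adduct persists until the acidic work-up that releases the ketone and cleaves the silyl ether, so that the aryllithium adds only once and the lactate stereocentre is never exposed to base as a ketone.

Step 8
Reactants: 19 (2S)-1-[(2S,3S)-2-(3,4-dimethoxyphenyl)-7-methoxy-3-methyl-2,3-dihydro-1-benzofuran-5-yl]-2-hydroxypropan-1-one
Product: 20 (1R,2S)-1-[(2S,3S)-2-(3,4-dimethoxyphenyl)-7-methoxy-3-methyl-2,3-dihydro-1-benzofuran-5-yl]propane-1,2-diol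
Conditions: Zn(BH4)2, Et2O/THF, −20 → 0 °C; aq. NH4Cl work-up
Reagents that add atoms: none
Why: Chelation-controlled reduction (Cram chelate model), in which zinc bridges the carbonyl and α-hydroxyl oxygens in a five-membered ring and hydride is delivered to the face anti to the C2' methyl group, which should give the (1R) carbinol and thus the erythro (1R,2S) diol.

**Compound list**

1 | 4-bromo-2-methoxy-6-methylaniline | COc1cc(Br)cc(C)c1N | starting material
2 | 4-bromo-2-methoxy-6-methylbenzenediazonium chloride | COc1cc(Br)cc(C)c1[N+]#N.[Cl-] | intermediate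
3 | 5-bromo-2-iodo-1-methoxy-3-methylbenzene | COc1cc(Br)cc(C)c1I | intermediate
4 | (1R,2S,5R)-(−)-menthyl (S)-p-toluenesulfinate | Cc1ccc(cc1)[S@@](=O)O[C@@H]1C[C@H](C)CC[C@H]1C(C)C | starting material
5 | (4-bromo-2-methoxy-6-methylphenyl)magnesium chloride | COc1cc(Br)cc(C)c1[Mg]Cl | intermediate
6 | (S)-5-bromo-1-methoxy-3-methyl-2-(p-tolylsulfinyl)benzene | Cc1cc(Br)cc(OC)c1[S@@](=O)c1ccc(C)cc1 | intermediate
7 | {5-bromo-3-methoxy-2-[(S)-p-tolylsulfinyl]benzyl}lithium | [Li]Cc1cc(Br)cc(OC)c1[S@@](=O)c1ccc(C)cc1 | intermediate
8 | (S)-5-bromo-1-ethyl-3-methoxy-2-(p-tolylsulfinyl)benzene | CCc1cc(Br)cc(OC)c1[S@@](=O)c1ccc(C)cc1 | intermediate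
9 | 3,4-dimethoxybenzaldehyde | COc1ccc(C=O)cc1OC | starting material
10 | (1-{5-bromo-3-methoxy-2-[(S)-p-tolylsulfinyl]phenyl}ethyl)lithium, oxygen-chelated, carbon configuration not fixed | CC([Li])c1cc(Br)cc(OC)c1[S@@](=O)c1ccc(C)cc1 | intermediate
11 | lithium (1S,2S)-2-{5-bromo-3-methoxy-2-[(S)-p-tolylsulfinyl]phenyl}-1-(3,4-dimethoxyphenyl)propan-1-olate | COc1ccc(cc1OC)[C@@H]([O-])[C@@H](C)c1cc(Br)cc(OC)c1[S@@](=O)c1ccc(C)cc1.[Li+] | intermediate
12 | (2S,3S)-5-bromo-2-(3,4-dimethoxyphenyl)-7-methoxy-3-methyl-2,3-dihydro-1-benzofuran | COc1ccc([C@H]2Oc3c(OC)cc(Br)cc3[C@@H]2C)cc1OC | intermediate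
13 | ethyl (S)-lactate | CCOC(=O)[C@H](C)O | starting material
14 | (S)-2-hydroxy-N-methoxy-N-methylpropanamide | CON(C)C(=O)[C@H](C)O | intermediate
15 | (S)-N-methoxy-N-methyl-2-(triethylsilyloxy)propanamide | CON(C)C(=O)[C@H](C)O[Si](CC)(CC)CC | intermediate
16 | [(2S,3S)-2-(3,4-dimethoxyphenyl)-7-methoxy-3-methyl-2,3-dihydro-1-benzofuran-5-yl]lithium | COc1ccc([C@H]2Oc3c(OC)cc([Li])cc3[C@@H]2C)cc1OC | intermediate
17 | lithium salt of the tetrahedral adduct of 16 and 15 (new carbinolamine carbon not defined) | COc1ccc([C@H]2Oc3c(OC)cc(C([O-])(N(C)OC)[C@H](C)O[Si](CC)(CC)CC)cc3[C@@H]2C)cc1OC.[Li+] | intermediate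
18 | (2S)-1-[(2S,3S)-2-(3,4-dimethoxyphenyl)-7-methoxy-3-methyl-2,3-dihydro-1-benzofuran-5-yl]-2-(triethylsilyloxy)propan-1-one | COc1ccc([C@H]2Oc3c(OC)cc(C(=O)[C@H](C)O[Si](CC)(CC)CC)cc3[C@@H]2C)cc1OC | intermediate
19 | (2S)-1-[(2S,3S)-2-(3,4-dimethoxyphenyl)-7-methoxy-3-methyl-2,3-dihydro-1-benzofuran-5-yl]-2-hydroxypropan-1-one | COc1ccc([C@H]2Oc3c(OC)cc(C(=O)[C@H](C)O)cc3[C@@H]2C)cc1OC | intermediate
20 | (1R,2S)-1-[(2S,3S)-2-(3,4-dimethoxyphenyl)-7-methoxy-3-methyl-2,3-dihydro-1-benzofuran-5-yl]propane-1,2-diol | COc1ccc([C@H]2Oc3c(OC)cc([C@@H](O)[C@H](C)O)cc3[C@@H]2C)cc1OC | target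

**Step count**

Total: 8 steps. Longest linear sequence: 6 steps (1, 2, 3, 4, 7, 8); steps 5 and 6 form the side branch.

**Steps most likely to fail**

Step 4. The alkoxide may fail to close onto C7a at temperatures that the aryl bromide and the sulfoxide tolerate, and facial selectivity at the aldehyde carbon may be low. The fallback sets out from 8 (with 9) and comes back at 12, using known reactions only. 8 is lithiated and added to 9 as above, but the mixture is quenched at −78 °C with aq. NH4Cl to give the sulfinyl carbinol (1S,2S)-2-{5-bromo-3-methoxy-2-[(S)-p-tolylsulfinyl]phenyl}-1-(3,4-dimethoxyphenyl)propan-1-ol F1, at which stage any carbinol epimer can be removed by chromatography. Sulfoxide–magnesium exchange (i-PrMgCl·LiCl, 2.2 equiv, THF, −50 °C, a temperature at which the bromide should not exchange) followed by an iodine quench should convert F1 in one flask into the iodo carbinol (1S,2S)-2-(5-bromo-2-iodo-3-methoxyphenyl)-1-(3,4-dimethoxyphenyl)propan-1-ol F2. Ullmann-type intramolecular O-arylation (CuI 10 mol %, 1,10-phenanthroline, Cs2CO3, toluene, 100 °C), in which the iodide reacts before the bromide, should then give 12.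

Step 2. Substitution at sulfur by the doubly ortho-substituted Grignard reagent may be slow, and attack of the Grignard reagent on the product sulfoxide (ligand exchange) may erode yield and enantiopurity. The fallback sets out from 3 and comes back at 6, and moves stereocontrol from a chiral sulfinyl donor to an enantioselective oxidation. 3 is coupled with 4-methylbenzenethiol at the iodide (Pd2(dba)3, Xantphos, i-Pr2NEt, dioxane, 90 °C) to give the diaryl sulfide 5-bromo-1-methoxy-3-methyl-2-(p-tolylsulfanyl)benzene F3. F3 is then oxidised at sulfur under Kagan-type conditions (Ti(Oi-Pr)4, diethyl tartrate, water, cumene hydroperoxide, CH2Cl2, −20 °C), the tartrate enantiomer being chosen for the (S) sulfoxide and the product enriched by crystallisation, to return at 6.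

Step 8. Chelation may be incomplete, giving poor facial selectivity at the ketone and the threo diol alongside the erythro one. The fallback sets out from 19 and comes back at 20 without a new compound, and replaces substrate (chelate) control by catalyst control. 19 is reduced by asymmetric transfer hydrogenation with RuCl(p-cymene)[(S,S)-TsDPEN] in HCO2H/Et3N at rt; the usual facial preference of this catalyst for aryl ketones should give the (1R) carbinol here, the descriptor following from the higher rank of the hydroxylated carbon.

**Further compounds**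

F1 | step 4 | (1S,2S)-2-{5-bromo-3-methoxy-2-[(S)-p-tolylsulfinyl]phenyl}-1-(3,4-dimethoxyphenyl)propan-1-ol | COc1ccc(cc1OC)[C@@H](O)[C@@H](C)c1cc(Br)cc(OC)c1[S@@](=O)c1ccc(C)cc1
F2 | step 4 | (1S,2S)-2-(5-bromo-2-iodo-3-methoxyphenyl)-1-(3,4-dimethoxyphenyl)propan-1-ol | COc1ccc(cc1OC)[C@@H](O)[C@@H](C)c1cc(Br)cc(OC)c1I
F3 | step 2 | 5-bromo-1-methoxy-3-methyl-2-(p-tolylsulfanyl)benzene | Cc1ccc(Sc2c(C)cc(Br)cc2OC)cc1
F0 | step 8 | none | none
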